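**Strategy.** Everything rests on disconnecting the C2–C3 bond of the pyranone ring (ring C). The feature exploited is the C2–H bond: C2 is a benzylic methine on O1, so it is read as one C–H of an aryl benzyl ether CH2 lying 1,6 to C3. Ring B is therefore hung on the ring A phenol as a plain benzyl ether, the acetyl group becomes a terminal α-diazoketone, and a chiral dirhodium tetracarboxylate inserts the C3 carbene into one enantiotopic benzylic C–H bond. This single operation closes ring C, forms C2–C3 and sets the 2S centre. The precursor is an open diazoketone benzyl ether carrying both terpenoid chains and four silyl ethers.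

Key step: step 10

In step 10 whichever enantiomer of Rh2(PTTL)4 delivers the 2S product is used. TBS = tert-butyldimethylsilyl. All phenols are carried as TBS ethers because a silyl ether has no C–H bond next to oxygen for the carbene to attack and is removed without base.

**Ring A fragment**

Step 1
Reactants: 1 2',4',6'-trihydroxyacetophenone
Product: 2 1-[2,4-bis(tert-butyldimethylsilyloxy)-6-hydroxyphenyl]ethanone
Conditions: TBSCl (2.2 equiv), imidazole, DMF, 0 °C to rt
Reagents that add atoms: tert-butyldimethylsilyl chloride, CC(C)(C)[Si](C)(C)Cl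
Why: Phenol silylation should take the 4-OH and one of the two equivalent ortho OH groups, while the last OH is held back by its hydrogen bond to the acetyl carbonyl and by crowding.

Step 2
Reactants: 2 1-[2,4-bis(tert-butyldimethylsilyloxy)-6-hydroxyphenyl]ethanone; 3 3-methylbut-2-en-1-ol (prenol)
Product: 4 1-[2,4-bis(tert-butyldimethylsilyloxy)-6-(3-methylbut-2-en-1-yloxy)phenyl]ethanone
Conditions: PPh3, DIAD, THF, 0 °C to rt
Reagents that add atoms: none
Why: Mitsunobu etherification of the acidic chelated phenol at the primary allylic carbon should proceed without allylic transposition under neutral conditions that spare the aryl silyl ethers.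

Step 3
Reactants: 4 1-[2,4-bis(tert-butyldimethylsilyloxy)-6-(3-methylbut-2-en-1-yloxy)phenyl]ethanone
Product: 7 1-[2,4-bis(tert-butyldimethylsilyloxy)-6-hydroxy-3-(3-methylbut-2-en-1-yl)phenyl]ethanone, via ortho-dienone 5 (not isolated), via para-dienone 6 (not isolated)
Conditions: N,N-diethylaniline, 200 °C, sealed tube
Reagents that add atoms: none
Why: In this tandem aromatic Claisen–Cope (para-Claisen) rearrangement a [3,3] shift to the free ortho carbon gives 5, whose crowded tertiary allyl group should be relayed by a second [3,3] shift to the para carbon (6) before enolisation, so the prenyl group arrives with normal connectivity between the two silyloxy groups and the phenol is regenerated next to the acetyl group.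

**Ring B fragment**

Step 4
Reactants: 8 3-bromo-4,5-dihydroxybenzaldehyde
Product: 9 3-bromo-4,5-bis(tert-butyldimethylsilyloxy)benzaldehyde
Conditions: TBSCl (2.5 equiv), imidazole, DMF, rt
Reagents that add atoms: tert-butyldimethylsilyl chloride, CC(C)(C)[Si](C)(C)Cl
Why: Standard imidazole-mediated silylation of both catechol hydroxyls; the aldehyde and aryl bromide are inert.

Step 5
Reactants: 10 geranyl chloride, (2E)-1-chloro-3,7-dimethylocta-2,6-diene
Product: 11 tributyl[(2E)-3,7-dimethylocta-2,6-dien-1-yl]stannane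
Conditions: Bu3SnH, LiN(i-Pr)2, THF, 0 °C; then 10, −78 °C to rt
Reagents that add atoms: tributyltin hydride, CCCC[SnH](CCCC)CCCC
Why: SN2 displacement of the primary allylic chloride by tributylstannyllithium should keep the E-trisubstituted double bond in place.

Step 6
Reactants: 9 3-bromo-4,5-bis(tert-butyldimethylsilyloxy)benzaldehyde; 11 tributyl[(2E)-3,7-dimethylocta-2,6-dien-1-yl]stannane
Product: 12 3-[(2E)-3,7-dimethylocta-2,6-dien-1-yl]-4,5-bis(tert-butyldimethylsilyloxy)benzaldehyde
Conditions: Pd(PPh3)4 (5 mol %), DMF, 90 °C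
Reagents that add atoms: none
Why: In this Stille cross-coupling, oxidative addition of zerovalent palladium into the aryl bromide, transmetalation and reductive elimination at the less substituted allyl terminus should give the linear E-geranyl arene under neutral, fluoride-free conditions that leave the aldehyde and silyl ethers alone.

Step 7
Reactants: 12 3-[(2E)-3,7-dimethylocta-2,6-dien-1-yl]-4,5-bis(tert-butyldimethylsilyloxy)benzaldehyde
Product: 13 {3-[(2E)-3,7-dimethylocta-2,6-dien-1-yl]-4,5-bis(tert-butyldimethylsilyloxy)phenyl}methanol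
Conditions: NaBH4, THF–MeOH (4:1), 0 °C
Reagents that add atoms: none
Why: Chemoselective borohydride reduction of the aldehyde; the isolated olefins and aryl silyl ethers should be untouched at 0 °C.

**Union, key step and end game**

Step 8
Reactants: 7 1-[2,4-bis(tert-butyldimethylsilyloxy)-6-hydroxy-3-(3-methylbut-2-en-1-yl)phenyl]ethanone; 13 {3-[(2E)-3,7-dimethylocta-2,6-dien-1-yl]-4,5-bis(tert-butyldimethylsilyloxy)phenyl}methanol
Product: 14 1-[2,4-bis(tert-butyldimethylsilyloxy)-6-({3-[(2E)-3,7-dimethylocta-2,6-dien-1-yl]-4,5-bis(tert-butyldimethylsilyloxy)phenyl}methoxy)-3-(3-methylbut-2-en-1-yl)phenyl]ethanone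
Conditions: PPh3, DIAD, toluene–THF, 0 °C to rt
Reagents that add atoms: none
Why: Mitsunobu etherification should join the only free phenol of 7 to the primary benzylic alcohol under neutral conditions, avoiding an unstable electron-rich benzyl halide and base-induced silyl migration.

Step 9
Reactants: 14 the aryl benzyl ether acetophenone
Product: 16 2-diazo-1-[2,4-bis(tert-butyldimethylsilyloxy)-6-({3-[(2E)-3,7-dimethylocta-2,6-dien-1-yl]-4,5-bis(tert-butyldimethylsilyloxy)phenyl}methoxy)-3-(3-methylbut-2-en-1-yl)phenyl]ethanone, via trifluoroacetyl 1,3-diketone 15 (not isolated)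
Conditions: LiN(SiMe3)2, THF, −78 °C; CF3CO2CH2CF3; then MsN3, Et3N, H2O, MeCN, rt
Reagents that add atoms: methanesulfonyl azide, CS(=O)(=O)N=[N+]=[N-]; 2,2,2-trifluoroethyl trifluoroacetate, O=C(OCC(F)(F)F)C(F)(F)F (its atoms are carried only by intermediate 15)
Why: In this detrifluoroacetylative diazo transfer (Danheiser procedure), Claisen trifluoroacetylation of the kinetic lithium enolate activates the methyl group, and sulfonyl azide transfer with loss of the trifluoroacetyl group as its sulfonamide should deliver the terminal α-diazoketone.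

Step 10
Reactants: 16 the α-diazoketone
Product: 17 (2S)-5,7-bis(tert-butyldimethylsilyloxy)-2-{3-[(2E)-3,7-dimethylocta-2,6-dien-1-yl]-4,5-bis(tert-butyldimethylsilyloxy)phenyl}-6-(3-methylbut-2-en-1-yl)-2,3-dihydro-4H-chromen-4-one
Conditions: Rh2(PTTL)4 (dirhodium tetrakis[N-phthaloyl-tert-leucinate], 1–2 mol %, the enantiomer that delivers (2S)-17), CH2Cl2, slow addition of 16 at high dilution, 0 °C to rt
Reagents that add atoms: none
Why: Rh2(PTTL)4 should expel N2 from 16 to give an electrophilic rhodium-bound carbene at the future C3, which inserts through a concerted, asynchronous, hydride-transfer-like three-centre transition state into a C–H bond of the OCH2Ar group, forming the C2–C3 bond and leaving the carbene carbon as the C3 methylene. The closest known reaction type is the chiral dirhodium tetracarboxylate-catalysed intramolecular C–H insertion of ortho-alkoxyaryl α-diazoketones to 2-substituted chroman-4-ones. Ring C is closed as a 1,6-C–H insertion through a six-membered array (C3, C4, C4a, C8a, O1, C2), with the carbene carbon ending inside the new ring. The C2 stereocentre is controlled by the catalyst, which selects one of the two enantiotopic benzylic hydrogens inside the chiral pocket formed by the phthalimido walls. The step needs insertion to win over oxonium-ylide formation with Stevens benzyl shift, olefin cyclopropanation, Wolff rearrangement and insertion elsewhere: the targeted C–H is the only one in a 1,6 relation that is doubly activated (α to oxygen and benzylic on an electron-rich ring), the other ortho oxygen is a silyl ether with no adjacent C–H, the prenyl and geranyl double bonds could be reached only through strained meta-bridged macrocycles, and slow addition at high dilution suppresses bimolecular pathways. Rhodium carboxylates are chosen over copper catalysts because they favour insertion over ylide chemistry at an aryl ether oxygen.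

Step 11
Reactants: 17 the tetrasilylated flavanone
Product: 18 (2S)-2-{3-[(2E)-3,7-dimethylocta-2,6-dien-1-yl]-4,5-dihydroxyphenyl}-5,7-dihydroxy-6-(3-methylbut-2-en-1-yl)-2,3-dihydro-4H-chromen-4-one
Conditions: Et3N·3HF, THF, rt, degassed
Reagents that add atoms: none
Why: Fluoride-mediated cleavage of the four aryl silyl ethers under buffered, non-basic conditions should avoid retro-oxa-Michael opening of the 5-hydroxyflavanone (racemisation at C2) and acid-induced cyclisation of the prenyl and geranyl groups.

**Compound list**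

1 | 2',4',6'-trihydroxyacetophenone | CC(=O)c1c(O)cc(O)cc1O | starting material
2 | 1-[2,4-bis(TBS-oxy)-6-hydroxyphenyl]ethanone | CC(=O)c1c(O)cc(O[Si](C)(C)C(C)(C)C)cc1O[Si](C)(C)C(C)(C)C | intermediate
3 | 3-methylbut-2-en-1-ol (prenol) | CC(C)=CCO | starting material
4 | 1-[2,4-bis(TBS-oxy)-6-(prenyloxy)phenyl]ethanone | CC(=O)c1c(OCC=C(C)C)cc(O[Si](C)(C)C(C)(C)C)cc1O[Si](C)(C)C(C)(C)C | intermediate
5 | ortho-dienone: 2-acetyl-3,5-bis(TBS-oxy)-6-(2-methylbut-3-en-2-yl)cyclohexa-2,4-dien-1-one (racemic) | CC(=O)C1=C(O[Si](C)(C)C(C)(C)C)C=C(O[Si](C)(C)C(C)(C)C)C(C(C)(C)C=C)C1=O | intermediate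
6 | para-dienone: 2-acetyl-3,5-bis(TBS-oxy)-4-(3-methylbut-2-en-1-yl)cyclohexa-2,5-dien-1-one (racemic) | CC(=O)C1=C(O[Si](C)(C)C(C)(C)C)C(CC=C(C)C)C(O[Si](C)(C)C(C)(C)C)=CC1=O | intermediate
7 | 1-[2,4-bis(TBS-oxy)-6-hydroxy-3-(3-methylbut-2-en-1-yl)phenyl]ethanone | CC(=O)c1c(O)cc(O[Si](C)(C)C(C)(C)C)c(CC=C(C)C)c1O[Si](C)(C)C(C)(C)C | intermediate
8 | 3-bromo-4,5-dihydroxybenzaldehyde | O=Cc1cc(O)c(O)c(Br)c1 | starting material
9 | 3-bromo-4,5-bis(TBS-oxy)benzaldehyde | O=Cc1cc(O[Si](C)(C)C(C)(C)C)c(O[Si](C)(C)C(C)(C)C)c(Br)c1 | intermediate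
10 | geranyl chloride | CC(C)=CCC/C(C)=C/CCl | starting material
11 | tributyl[(2E)-3,7-dimethylocta-2,6-dien-1-yl]stannane | CC(C)=CCC/C(C)=C/C[Sn](CCCC)(CCCC)CCCC | intermediate
12 | 3-[(2E)-geranyl]-4,5-bis(TBS-oxy)benzaldehyde | CC(C)=CCC/C(C)=C/Cc1cc(C=O)cc(O[Si](C)(C)C(C)(C)C)c1O[Si](C)(C)C(C)(C)C | intermediate
13 | {3-[(2E)-geranyl]-4,5-bis(TBS-oxy)phenyl}methanol | CC(C)=CCC/C(C)=C/Cc1cc(CO)cc(O[Si](C)(C)C(C)(C)C)c1O[Si](C)(C)C(C)(C)C | intermediate
14 | aryl benzyl ether acetophenone (ring A acetophenone O-alkylated with the ring B benzyl group) | CC(C)=CCC/C(C)=C/Cc1cc(COc2cc(O[Si](C)(C)C(C)(C)C)c(CC=C(C)C)c(O[Si](C)(C)C(C)(C)C)c2C(C)=O)cc(O[Si](C)(C)C(C)(C)C)c1O[Si](C)(C)C(C)(C)C | intermediate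
15 | trifluoroacetyl 1,3-diketone of 14 | CC(C)=CCC/C(C)=C/Cc1cc(COc2cc(O[Si](C)(C)C(C)(C)C)c(CC=C(C)C)c(O[Si](C)(C)C(C)(C)C)c2C(=O)CC(=O)C(F)(F)F)cc(O[Si](C)(C)C(C)(C)C)c1O[Si](C)(C)C(C)(C)C | intermediate
16 | terminal α-diazoketone | CC(C)=CCC/C(C)=C/Cc1cc(COc2cc(O[Si](C)(C)C(C)(C)C)c(CC=C(C)C)c(O[Si](C)(C)C(C)(C)C)c2C(=O)C=[N+]=[N-])cc(O[Si](C)(C)C(C)(C)C)c1O[Si](C)(C)C(C)(C)C | intermediate
17 | (2S)-tetrakis-TBS derivative of the target | CC(C)=CCC/C(C)=C/Cc1cc([C@@H]2CC(=O)c3c(cc(O[Si](C)(C)C(C)(C)C)c(CC=C(C)C)c3O[Si](C)(C)C(C)(C)C)O2)cc(O[Si](C)(C)C(C)(C)C)c1O[Si](C)(C)C(C)(C)C | intermediate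
18 | (2S)-2-{3-[(2E)-3,7-dimethylocta-2,6-dien-1-yl]-4,5-dihydroxyphenyl}-5,7-dihydroxy-6-(3-methylbut-2-en-1-yl)-2,3-dihydro-4H-chromen-4-one | CC(C)=CCC/C(C)=C/Cc1cc([C@@H]2CC(=O)c3c(cc(O)c(CC=C(C)C)c3O)O2)cc(O)c1O | target

**Step count.** Total: 11 steps. Longest linear sequence: 7 steps (steps 1, 2, 3, 8, 9, 10, 11; the ring B branch 4, 6, 7, 8, 9, 10, 11 is equally long).

**Steps most likely to fail**

Step 10. The carbene may be diverted to attack at the ether oxygen followed by a 1,2-benzyl shift, or the catalyst may discriminate poorly between the two enantiotopic benzylic hydrogens. The fallback sets out from 14 and uses a more selective acceptor/acceptor carbenoid. The lithium enolate of 14 (LiN(SiMe3)2, THF, −78 °C) would be C-acylated with di-tert-butyl dicarbonate to the tert-butyl β-keto ester F1. Regitz diazo transfer (4-acetamidobenzenesulfonyl azide, Et3N, MeCN) would give the α-diazo-β-keto ester F2. Rh2(PTTL)4 (enantiomer chosen for the C2 configuration of F3), a catalyst class established for α-diazo-β-keto esters, would then effect the same 1,6-C–H insertion to the 3-tert-butoxycarbonyl flavanone F3. Catalytic TsOH in toluene at 70 °C would remove isobutene and CO2 through the neutral enol, without an enolate that could open ring C, and the route is rejoined at 17.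

Step 6. Transmetalation through the substituted allyl terminus may give the branched isomer, π-allyl interconversion may erode the E geometry, and oxidative addition at the hindered, electron-rich bromide may be slow. The fallback sets out from 9 and reverses the polarity of the coupling. Miyaura borylation (B2pin2, PdCl2(dppf), KOAc, dioxane, 80 °C) would give the aryl boronate F4. Suzuki allyl–aryl coupling of F4 with geranyl chloride 10 (Pd(PPh3)4, anhydrous K3PO4, toluene, 60 °C) should deliver the aryl group to the unhindered terminus of a syn π-geranyl palladium intermediate, and the route is rejoined at 12.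

Step 3. The rearrangement may stop at the ortho stage by enolisation, giving the reverse-prenyl isomer, or the silyl ethers may migrate or be lost at 200 °C. The fallback sets out from 1 and installs the prenyl group directly on carbon. C-Prenylation of 1 with 1-bromo-3-methylbut-2-ene and DBU in THF would give 2,4,6-trihydroxy-3-prenylacetophenone F5, a single regioisomer because 1 is symmetric. Silylation of the non-chelated 4-OH (TBSCl, 1.0 equiv, imidazole, CH2Cl2, 0 °C) would give F6. Mitsunobu etherification with 13 at the less hindered of the two chelated hydroxyls (the one not flanked by the prenyl group) would give the mono-phenol F7. Silylation of the remaining hindered phenol (TBSOTf, 2,6-lutidine, CH2Cl2) rejoins the route at 14.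

**Further compounds**

F1 | step 10 | tert-butyl β-keto ester of 14 | CC(C)=CCC/C(C)=C/Cc1cc(COc2cc(O[Si](C)(C)C(C)(C)C)c(CC=C(C)C)c(O[Si](C)(C)C(C)(C)C)c2C(=O)CC(=O)OC(C)(C)C)cc(O[Si](C)(C)C(C)(C)C)c1O[Si](C)(C)C(C)(C)C
F2 | step 10 | tert-butyl α-diazo-β-keto ester | CC(C)=CCC/C(C)=C/Cc1cc(COc2cc(O[Si](C)(C)C(C)(C)C)c(CC=C(C)C)c(O[Si](C)(C)C(C)(C)C)c2C(=O)C(=[N+]=[N-])C(=O)OC(C)(C)C)cc(O[Si](C)(C)C(C)(C)C)c1O[Si](C)(C)C(C)(C)C
F3 | step 10 | (2S)-3-tert-butoxycarbonyl derivative of 17 (C3 epimers) | CC(C)=CCC/C(C)=C/Cc1cc([C@@H]2C(C(=O)OC(C)(C)C)C(=O)c3c(cc(O[Si](C)(C)C(C)(C)C)c(CC=C(C)C)c3O[Si](C)(C)C(C)(C)C)O2)cc(O[Si](C)(C)C(C)(C)C)c1O[Si](C)(C)C(C)(C)C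
F4 | step 6 | 3,4-bis(TBS-oxy)-5-(4,4,5,5-tetramethyl-1,3,2-dioxaborolan-2-yl)benzaldehyde | O=Cc1cc(O[Si](C)(C)C(C)(C)C)c(O[Si](C)(C)C(C)(C)C)c(B2OC(C)(C)C(C)(C)O2)c1
F5 | step 3 | 1-[2,4,6-trihydroxy-3-(3-methylbut-2-en-1-yl)phenyl]ethanone | CC(=O)c1c(O)cc(O)c(CC=C(C)C)c1O
F6 | step 3 | 1-[4-(TBS-oxy)-2,6-dihydroxy-3-(3-methylbut-2-en-1-yl)phenyl]ethanone | CC(=O)c1c(O)cc(O[Si](C)(C)C(C)(C)C)c(CC=C(C)C)c1O
F7 | step 3 | analogue of 14 with a free hydroxyl in place of the silyloxy group next to the acetyl group | CC(C)=CCC/C(C)=C/Cc1cc(COc2cc(O[Si](C)(C)C(C)(C)C)c(CC=C(C)C)c(O)c2C(C)=O)cc(O[Si](C)(C)C(C)(C)C)c1O[Si](C)(C)C(C)(C)C
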